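**Plan**

- Retrosynthesis: removing the O3 and O8 esters and the C12 ester leads back to a 5-hydroxyeudesma-4(15),11-dien-8-one with C3 unoxidised. Ring A is then cut at C1–C10 and at C3–C4, leaving a ring-B hydroxy enone (C5 carbinol carrying the C4≡C15 ethynyl group) and a C1–C3 1,3-dimetallopropane. The enone goes back to (S)-carvone by removing the C8 oxygen and the ethynyl group.
- Forward: ring B is bought as (S)-carvone, ethynylated at C5 and oxidised at C8. Ring A is then annulated in one operation (C10–C1 by 1,4-addition, C3–C4 by carbometalation). The remaining steps adjust C7, C8, C3 and C12.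
- Stereochemistry: C7 is bought. C5 follows from C7 (axial ethynylation) and C10 from C5 (alkoxide-directed delivery). C7 is then inverted to its equatorial position under thermodynamic control, C8 is set by equatorial hydride attack, and C3 by hydride delivered from the C5 hydroxyl.
- Enabling feature: C5 is both γ to the C8 carbonyl (across C9=C10) and propargylic to C4≡C15. One magnesium alkoxide on C5 can therefore steer a carbon nucleophile to C10 and a second one to C4; when both belong to one C3 chain, the six-membered ring A (C1–C5, C10) closes.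

Key step: step 4

Remark on the chemistry: eudesmane numbering is used in the names (ring A = C1–C5 and C10; ring B = C5–C10; C14 = methyl on C10; C15 = methylidene carbon on C4; C11–C13 = side chain on C7, C12 being the oxidised carbon). The alcohol from step 8 is drawn as the 3α epimer; either epimer serves, because step 9 removes this centre.

**Step 1**
Reactants: 1 (S)-(+)-carvone
Product: 2 (1R,5S)-1-ethynyl-2-methyl-5-(prop-1-en-2-yl)cyclohex-2-en-1-ol
Conditions: HC≡CMgBr (1.5 equiv), THF, −20 °C to rt; then H2O
Reagents that add atoms: ethynylmagnesium bromide, C#C[Mg]Br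
Why: 1,2-addition of an alkynyl Grignard reagent to the enone carbonyl, in which attack along the axial trajectory anti to the pseudo-equatorial isopropenyl group should place the ethynyl group trans and the new C5 hydroxyl cis to the isopropenyl group, so that C5 is relayed from the bought C7 centre.

**Step 2**
Reactants: 2 (1R,5S)-1-ethynyl-2-methyl-5-(prop-1-en-2-yl)cyclohex-2-en-1-ol
Product: 3 (4R,6S)-4-ethynyl-4-hydroxy-3-methyl-6-(prop-1-en-2-yl)cyclohex-2-en-1-one
Conditions: dirhodium tetrakis(caprolactamate) Rh2(cap)4 (1 mol %), t-BuOOH (70 % aq, 5 equiv), K2CO3 (0.5 equiv), CH2Cl2, rt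
Reagents that add atoms: tert-butyl hydroperoxide, CC(C)(C)OO
Why: rhodium-catalysed radical allylic C–H oxidation should convert C8, the only ring methylene allylic to the trisubstituted alkene (the other allylic site, C5, is quaternary), into the enone carbonyl, while the free tertiary alcohol cannot undergo the oxidative transposition seen with chromium oxidants; no stereocentre is formed.

**Step 3**
Reactants: 4 1,3-dibromopropane
Product: 5 1,3-bis(bromomagnesio)propane
Conditions: Mg turnings (4 equiv), Et2O, rt, slow addition; decanted and titrated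
Reagents that add atoms: magnesium, [Mg]
Why: Grignard formation by magnesium insertion into both C–Br bonds gives the known 1,3-di-Grignard reagent, which is titrated and used in excess because 1,3-elimination to cyclopropane lowers its concentration.

**Step 4**
Reactants: 3 (4R,6S)-4-ethynyl-4-hydroxy-3-methyl-6-(prop-1-en-2-yl)cyclohex-2-en-1-one; 5 1,3-bis(bromomagnesio)propane
Product: 9 (5R,7S,10R)-5-hydroxyeudesma-4(15),11-dien-8-one, via chloromagnesium alkoxide 6 (not isolated), via conjugate adduct 7 (not isolated), via alkenylmagnesium 8 (not isolated)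
Conditions: t-BuMgCl (1.05 equiv), THF, −78 °C; cannulated into 5 (2 equiv), Et2O/THF, −78 to 0 °C; then CuBr·SMe2 (20 mol %), 0 °C to rt; then H2O
Reagents that add atoms: none
Why: Proposed new method: the chloromagnesium alkoxide at C5 binds one C–Mg end of the di-Grignard reagent and delivers it intramolecularly to C10 of the enone (closest known reaction: alkoxide-directed 1,4-addition of Grignard reagents to 4-oxido enones), which masks the C8 carbonyl as its magnesium enolate; once the copper salt is added, the remaining C3–Mg end adds to the carbinol-proximal alkyne carbon C4 in an anti-carbomagnesiation that leaves magnesium on C15 chelated to the C5 alkoxide (closest known reaction: copper-catalysed anti-addition of Grignard reagents to propargylic alkoxides, which is regiospecific for that carbon). Ring A (C1–C5, C10) is closed in the 6-exo-dig mode, and protonation on work-up reveals the C4=C15 methylidene group and the C8 ketone. The new quaternary centre C10 is controlled by the C5 alkoxide: delivery syn to oxygen puts C1 cis to O5 and the methyl group trans to it, which becomes the trans ring fusion of the target once C3 is tied to C4. The step needs 1,4- over 1,2-addition and conjugate addition before carbometalation; the first is secured by internal delivery from the alkoxide, the second by withholding copper until the enone is consumed at low temperature. Bridging of two enone molecules by one reagent molecule is suppressed by inverse addition into excess di-Grignard reagent, and the directing alkoxide together with the exo preference should exclude seven-membered closure at C15.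

**Step 5**
Reactants: 9 (5R,7S,10R)-5-hydroxyeudesma-4(15),11-dien-8-one
Product: 10 (5R,7R,10R)-5-hydroxyeudesma-4(15),11-dien-8-one
Conditions: DBU (0.2 equiv), CH2Cl2, 0 °C to rt, monitored
Reagents that add atoms: none
Why: base-mediated epimerisation through the C8 enolate under thermodynamic control should move the axial 7α-isopropenyl group, which is syn-diaxial to the 5α-hydroxyl, to the equatorial 7β position; a weak amidine base in an aprotic solvent is chosen so that α-reprotonation outruns migration of the side-chain alkene into conjugation.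

**Step 6**
Reactants: 10 (5R,7R,10R)-5-hydroxyeudesma-4(15),11-dien-8-one
Product: 11 (5R,7R,8R,10R)-eudesma-4(15),11-diene-5,8-diol
Conditions: LiBH(s-Bu)3 (1.5 equiv), THF, −78 °C; then H2O
Reagents that add atoms: none
Why: ketone reduction with a bulky trialkylborohydride, in which equatorial attack from the α face (the axial β trajectory is shielded by the angular C10 methyl group) should give the axial 8β-alcohol cis to the 7β side chain.

**Step 7**
Reactants: 11 (5R,7R,8R,10R)-eudesma-4(15),11-diene-5,8-diol
Product: 12 (5R,7R,8R,10R)-5-hydroxyeudesma-4(15),11-dien-8-yl acetate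
Conditions: Ac2O, DMAP (cat.), pyridine, rt
Reagents that add atoms: acetic anhydride, CC(=O)OC(C)=O
Why: DMAP-catalysed acetylation (nucleophilic acyl substitution) of the secondary 8β-alcohol, the tertiary C5 hydroxyl being too hindered to react.

**Step 8**
Reactants: 12 (5R,7R,8R,10R)-5-hydroxyeudesma-4(15),11-dien-8-yl acetate
Product: 13 (3R,5S,7R,8R,10R)-3,5,12-trihydroxyeudesma-4(15),11(13)-dien-8-yl acetate
Conditions: SeO2 (0.5 equiv), t-BuOOH (5 equiv), CH2Cl2, rt
Reagents that add atoms: tert-butyl hydroperoxide, CC(C)(C)OO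
Why: selenium dioxide allylic hydroxylation (ene reaction followed by [2,3]-sigmatropic shift) should act at both 1,1-disubstituted alkenes, since C3 is the only allylic C–H site of the C4=C15 unit and the methyl group is the preferred site of the isopropenyl group; the configuration formed at C3 is not relied on.

**Step 9**
Reactants: 13 (3R,5S,7R,8R,10R)-3,5,12-trihydroxyeudesma-4(15),11(13)-dien-8-yl acetate
Product: 14 (5S,7R,8R,10R)-5-hydroxy-3,12-dioxoeudesma-4(15),11(13)-dien-8-yl acetate
Conditions: Dess–Martin periodinane (2.5 equiv), CH2Cl2, 0 °C to rt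
Reagents that add atoms: none
Why: Dess–Martin oxidation of the secondary allylic C3 alcohol and the primary allylic C12 alcohol to the enone and the enal, which leaves the tertiary alcohol and the acetate untouched and removes the C3 stereocentre.

**Step 10**
Reactants: 14 (5S,7R,8R,10R)-5-hydroxy-3,12-dioxoeudesma-4(15),11(13)-dien-8-yl acetate
Product: 15 (5S,7R,8R,10R)-8-acetoxy-5-hydroxy-3-oxoeudesma-4(15),11(13)-dien-12-oic acid
Conditions: NaClO2, NaH2PO4, 2-methyl-2-butene, t-BuOH/H2O, 0 °C to rt
Reagents that add atoms: sodium chlorite, [Na+].[O-]Cl=O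
Why: Pinnick oxidation of the α,β-unsaturated aldehyde to the acid, with 2-methyl-2-butene scavenging hypochlorite so that the two electron-poor methylidene groups survive.

**Step 11**
Reactants: 15 (5S,7R,8R,10R)-8-acetoxy-5-hydroxy-3-oxoeudesma-4(15),11(13)-dien-12-oic acid
Product: 16 methyl (5S,7R,8R,10R)-8-acetoxy-5-hydroxy-3-oxoeudesma-4(15),11(13)-dien-12-oate
Conditions: MeI, KHCO3, DMF, rt
Reagents that add atoms: iodomethane, CI
Why: O-alkylation of the carboxylate (SN2) under weakly basic conditions gives the methyl ester without exposing the enone, the acrylate or the acetate to strong base or to a diazoalkane.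

**Step 12**
Reactants: 16 methyl (5S,7R,8R,10R)-8-acetoxy-5-hydroxy-3-oxoeudesma-4(15),11(13)-dien-12-oate
Product: 17 methyl (3S,5S,7R,8R,10R)-8-acetoxy-3,5-dihydroxyeudesma-4(15),11(13)-dien-12-oate
Conditions: Me4NBH(OAc)3, AcOH/MeCN, −20 °C
Reagents that add atoms: none
Why: hydroxyl-directed reduction of the β-hydroxy ketone (Evans–Saksena reduction), in which hydride delivered from boron bound to the axial 5α-hydroxyl should reach the α face of C3 by 1,2-addition and give the 1,3-anti diol, that is the equatorial 3β-alcohol.

**Step 13**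
Reactants: 17 methyl (3S,5S,7R,8R,10R)-8-acetoxy-3,5-dihydroxyeudesma-4(15),11(13)-dien-12-oate
Product: 18 methyl (3S,5S,7R,8R,10R)-8-acetoxy-5-hydroxy-3-{[(2Z)-2-methylbut-2-enoyl]oxy}eudesma-4(15),11(13)-dien-12-oate
Conditions: angelic acid, 2,4,6-trichlorobenzoyl chloride, Et3N, toluene, rt; then 17, toluene, 80 °C
Reagents that add atoms: angelic acid, C/C=C(/C)C(=O)O
Why: Yamaguchi esterification through the preformed mixed anhydride should acylate the secondary allylic 3β-hydroxyl only (the tertiary 5-hydroxyl is inert), and leaving out a nucleophilic catalyst at the acylation stage is meant to keep the (Z)-alkene from isomerising to the tiglate.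

**Compound list**

1 | (S)-(+)-carvone, (5S)-2-methyl-5-(prop-1-en-2-yl)cyclohex-2-en-1-one | CC(=C)[C@@H]1CC(=O)C(C)=CC1 | starting material
2 | (1R,5S)-1-ethynyl-2-methyl-5-(prop-1-en-2-yl)cyclohex-2-en-1-ol (hydroxyl cis to isopropenyl) | CC(=C)[C@@H]1C[C@@](O)(C#C)C(C)=CC1 | intermediate
3 | (4R,6S)-4-ethynyl-4-hydroxy-3-methyl-6-(prop-1-en-2-yl)cyclohex-2-en-1-one | CC(=C)[C@@H]1C[C@@](O)(C#C)C(C)=CC1=O | intermediate
4 | 1,3-dibromopropane | BrCCCBr | starting material
5 | 1,3-bis(bromomagnesio)propane | Br[Mg]CCC[Mg]Br | intermediate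
6 | chloromagnesium alkoxide of 3 | CC(=C)[C@@H]1C[C@@](O[Mg]Cl)(C#C)C(C)=CC1=O | intermediate
7 | conjugate adduct: C8 bromomagnesium enolate and C5 chloromagnesium alkoxide carrying a 3-(bromomagnesio)propyl group on C10, cis to the C5 oxygen | CC(=C)[C@@H]1C[C@@](O[Mg]Cl)(C#C)[C@](C)(CCC[Mg]Br)C=C1O[Mg]Br | intermediate
8 | ring-closed alkenylmagnesium species (magnesium on C15, cis to C5) | CC(=C)[C@@H]1C[C@@]2(O[Mg]Cl)/C(=C\[Mg]Br)CCC[C@]2(C)C=C1O[Mg]Br | intermediate
9 | (5R,7S,10R)-5-hydroxyeudesma-4(15),11-dien-8-one (trans-decalin; 7α-isopropenyl cis to 5α-OH) | CC(=C)[C@@H]1C[C@@]2(O)C(=C)CCC[C@]2(C)CC1=O | intermediate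
10 | (5R,7R,10R)-5-hydroxyeudesma-4(15),11-dien-8-one (7β-isopropenyl) | CC(=C)[C@H]1C[C@@]2(O)C(=C)CCC[C@]2(C)CC1=O | intermediate
11 | (5R,7R,8R,10R)-eudesma-4(15),11-diene-5,8-diol (5α,8β) | CC(=C)[C@H]1C[C@@]2(O)C(=C)CCC[C@]2(C)C[C@H]1O | intermediate
12 | (5R,7R,8R,10R)-5-hydroxyeudesma-4(15),11-dien-8-yl acetate | CC(=C)[C@H]1C[C@@]2(O)C(=C)CCC[C@]2(C)C[C@H]1OC(C)=O | intermediate
13 | (3R,5S,7R,8R,10R)-3,5,12-trihydroxyeudesma-4(15),11(13)-dien-8-yl acetate | OCC(=C)[C@H]1C[C@@]2(O)C(=C)[C@H](O)CC[C@]2(C)C[C@H]1OC(C)=O | intermediate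
14 | (5S,7R,8R,10R)-5-hydroxy-3,12-dioxoeudesma-4(15),11(13)-dien-8-yl acetate | O=CC(=C)[C@H]1C[C@@]2(O)C(=C)C(=O)CC[C@]2(C)C[C@H]1OC(C)=O | intermediate
15 | (5S,7R,8R,10R)-8-acetoxy-5-hydroxy-3-oxoeudesma-4(15),11(13)-dien-12-oic acid | OC(=O)C(=C)[C@H]1C[C@@]2(O)C(=C)C(=O)CC[C@]2(C)C[C@H]1OC(C)=O | intermediate
16 | methyl (5S,7R,8R,10R)-8-acetoxy-5-hydroxy-3-oxoeudesma-4(15),11(13)-dien-12-oate | C=C(C(=O)OC)[C@H]1C[C@@]2(O)C(=C)C(=O)CC[C@]2(C)C[C@H]1OC(C)=O | intermediate
17 | methyl (3S,5S,7R,8R,10R)-8-acetoxy-3,5-dihydroxyeudesma-4(15),11(13)-dien-12-oate | C=C(C(=O)OC)[C@H]1C[C@@]2(O)C(=C)[C@@H](O)CC[C@]2(C)C[C@H]1OC(C)=O | intermediate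
18 | methyl (3S,5S,7R,8R,10R)-8-acetoxy-5-hydroxy-3-{[(2Z)-2-methylbut-2-enoyl]oxy}eudesma-4(15),11(13)-dien-12-oate | C=C(C(=O)OC)[C@H]1C[C@@]2(O)C(=C)[C@@H](OC(=O)/C(C)=C\C)CC[C@]2(C)C[C@H]1OC(C)=O | target

**Step count and risks**

Total steps: 13. Longest linear sequence: 12 (steps 1, 2 and 4–13 from compound 1).

Steps most likely to fail:

1. Step 4 (proposed new method). Proton transfer from the terminal alkyne to the organomagnesium centres may quench the second C–Mg end before ring closure. 1,4-Addition to the β,β-disubstituted enone may be slow, and the reagent may bridge two enone molecules or decay to cyclopropane. The fallback uses known reactions only, sets out from 3 and comes back at 9. The alkoxide of 3 (t-BuMgCl) undergoes alkoxide-directed 1,4-addition of (3-chloropropyl)magnesium bromide to give (3R,4S,6S)-3-(3-chloropropyl)-4-ethynyl-4-hydroxy-3-methyl-6-(prop-1-en-2-yl)cyclohexan-1-one F1. Finkelstein exchange (NaI, acetone) gives the iodide (3R,4S,6S)-4-ethynyl-4-hydroxy-3-(3-iodopropyl)-3-methyl-6-(prop-1-en-2-yl)cyclohexan-1-one F2. Bu3SnH/AIBN (slow addition, benzene, 80 °C) then closes ring A by 6-exo-dig cyclisation of the primary radical onto the alkyne and gives 9.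

2. Step 2. Hydrogen abstraction may not be site-selective (the tertiary allylic C7–H and the isopropenyl methyl compete with C8), and over-oxidation may occur. The fallback installs the C8 oxygen before the ethynyl group, sets out from 1 and comes back at 3. Silylation of 1 under equilibrating conditions gives the linear dienol silyl ether tert-butyl(dimethyl){[(5R)-2-methyl-5-(prop-1-en-2-yl)cyclohexa-1,3-dien-1-yl]oxy}silane F3. Vinylogous Rubottom oxidation (mCPBA, then mild acid) hydroxylates C8 anti to the isopropenyl group and gives (4R,5S)-4-hydroxy-2-methyl-5-(prop-1-en-2-yl)cyclohex-2-en-1-one F4. Excess HC≡CMgBr adds to the carbonyl to give (1R,4R,5S)-1-ethynyl-2-methyl-5-(prop-1-en-2-yl)cyclohex-2-ene-1,4-diol F5. MnO2 oxidises the secondary allylic alcohol selectively and gives 3.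

3. Step 5. Migration of the side-chain double bond into conjugation with the C8 carbonyl may compete with epimerisation at C7. The fallback replaces equilibration by conjugation followed by kinetic deconjugation, sets out from 9 and comes back at 10. NaOMe/MeOH drives 9 fully to the conjugated ketone (5R,10R)-5-hydroxyeudesma-4(15),7(11)-dien-8-one F6. Its extended lithium enolate (LDA, THF, −78 °C) is protonated at C7 with AcOH at −78 °C; protonation along the axial trajectory on the α face should give the equatorial 7β-isopropenyl ketone 10.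

Further compounds
F1 | step 4 | (3R,4S,6S)-3-(3-chloropropyl)-4-ethynyl-4-hydroxy-3-methyl-6-(prop-1-en-2-yl)cyclohexan-1-one | CC(=C)[C@@H]1C[C@@](O)(C#C)[C@](C)(CCCCl)CC1=O
F2 | step 4 | (3R,4S,6S)-4-ethynyl-4-hydroxy-3-(3-iodopropyl)-3-methyl-6-(prop-1-en-2-yl)cyclohexan-1-one | CC(=C)[C@@H]1C[C@@](O)(C#C)[C@](C)(CCCI)CC1=O
F3 | step 2 | tert-butyl(dimethyl){[(5R)-2-methyl-5-(prop-1-en-2-yl)cyclohexa-1,3-dien-1-yl]oxy}silane | CC(=C)[C@@H]1CC(O[Si](C)(C)C(C)(C)C)=C(C)C=C1
F4 | step 2 | (4R,5S)-4-hydroxy-2-methyl-5-(prop-1-en-2-yl)cyclohex-2-en-1-one | CC(=C)[C@@H]1CC(=O)C(C)=C[C@H]1O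
F5 | step 2 | (1R,4R,5S)-1-ethynyl-2-methyl-5-(prop-1-en-2-yl)cyclohex-2-ene-1,4-diol | CC(=C)[C@@H]1C[C@@](O)(C#C)C(C)=C[C@H]1O
F6 | step 5 | (5R,10R)-5-hydroxyeudesma-4(15),7(11)-dien-8-one | CC(C)=C1C[C@@]2(O)C(=C)CCC[C@]2(C)CC1=O
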